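My unit of account is one exchange: one incoming ligand placed on one complex.

| flask | starting complex | incoming ligand | leaving ligand | capture agent | time | remark |
|---|---|---|---|---|---|---|
| summer | 0.014 M | 0.0252 M | 0.0280 M | 0.280 mM | 5.0 min | a closed flask charged with all of it at once and left for 5.0 min |
| midnight | 0.014 M | 0.0252 M | 0.0280 M | 0.280 mM |  | one stirred flow tank at steady state, fed with the mixture as stated, mean residence time 5.0 min |
| noon | 0.014 M (fed, over 4.00 min) | 0.0252 M | 0.0280 M | 0.280 mM | 5.0 min | a stirred flask in which starting complex is dosed at a steady rate over 4.00 min without added volume, worked up at 5.0 min |
| autumn | 0.014 M | 0.0252 M (fed, over 4.00 min) | 0.0280 M | 0.280 mM | 5.0 min | all but incoming ligand at the start; incoming ligand goes in evenly over 4.00 min, the run ends at 5.0 min |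

    starting complex + incoming ligand ⇌ leaving ligand + complex with one exchanged (K1 = 67.7, k1 = 3.40 M⁻¹ s⁻¹)
    complex with one exchanged + incoming ligand ⇌ leaving ligand + complex with two exchanged (K2 = 0.943, k2 = 6.98 M⁻¹ s⁻¹)
    complex with two exchanged + incoming ligand ⇌ leaving ligand + complex with three exchanged (K3 = 10.8, k3 = 3.93 M⁻¹ s⁻¹)
    complex with three exchanged ⇌ isomer of the product (K4 = 0.62, k4 = 0.00687 s⁻¹)
    complex with two exchanged + capture agent → trapped intermediate (k5 = 0.723 M⁻¹ s⁻¹)
    leaving ligand → by-product carried off (k6 = 0.169 s⁻¹)

1. the set-up with the highest amount of complex with three exchanged at the outlet or at the end, in percent of the starting complex put in ("none" if the first two lie within 2 percentage points) (summer / midnight / noon / autumn / none)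
2. amount of complex with three exchanged at the outlet or at the end, in percent of the starting complex put in, summer
3. amount of complex with three exchanged at the outlet or at the end, in percent of the starting complex put in, midnight
4. amount of complex with three exchanged at the outlet or at the end, in percent of the starting complex put in, noon
5. amount of complex with three exchanged at the outlet or at the end, in percent of the starting complex put in, autumn

- the stated concentrations are those of everything mixed, before any reaction; amounts are the same in each set-up
- the feed brings no volume worth counting
- run time (summer): 5.0 min

1. Each exchange step consumes one incoming ligand, and full exchange costs 3 per complex. The charge offers 1.80 exchanges per complex. This exchange budget B, incoming ligand charged over starting complex charged, is smaller than that cost, so incoming ligand is the limiting reagent. The amounts are equal in each set-up, so B is too.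

2. Does the budget reach the complexes within the run? The first exchange has the smallest forward constant, below the other two. At the charged ligand concentration its pseudo-first-order time is τ = 1/(k1·cX) = 11.7 s, far shorter than 5.0 min. Leaving ligand, which feeds the ways back, halves every 4.10 s by being carried off, quicker than τ. So I reckon on the budget being paid out on complexes by the end of summer. The capture agent equals 2.00% of the starting complex, hardly any.

3. Placed on as few complexes as possible, the budget makes B/3 = 60.0% of the charge fully exchanged. The isomerisation, forward and back together, relaxes with a half-life of 38.6 s, shorter than the run. Once relaxed, it leaves the fraction 1/(1+K4) = 61.7% as complex with three exchanged.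

4. For a relaxed split my ceiling is therefore C = B/(3(1+K4)) = 37.0% of the charge, and I apply it to summer and noon. It does not carry over to midnight: with mean residence time t, the steady balance of the tank keeps the share (1+k4·t/K4)/(1+k4·t+k4·t/K4) = 67.7%, above the relaxed share, so its limit is 40.6%. In autumn, ligand goes in until 4.00 min, so I claim no ceiling there.

5. The recipes differ in how thinly the budget is spread. In noon, τ is far shorter than the dosing time 4.00 min, so early arrivals of starting complex collect their exchanges while later ones are still to come. I place noon first and above summer, and I rank no further by hand.

The forecast gives 22.5% for summer, 25.5% for midnight, 30% for noon and 24.5% for autumn, and names noon as best. Its ground is: “Dosing the starting complex keeps ligand in local excess and drives early material fully to the triple-exchanged complex”.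

The simulation puts noon first at 30.6%, with summer at 21.5%, midnight at 26.0% and autumn at 23.8%, so noon stands at 82.7% of C. In autumn, each moved with the other held, the answer has shifted by 5 points at incoming ligand 0.0224 M or 0.0278 M, and at starting complex 0.0158 M or 0.0127 M. As B, low ligand and high complex read 1.60 and 1.60, and high ligand and low complex read 1.98 and 1.99.

(The constants used here are those of an exercise; the flask was simulated.)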